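**Plan**

1. Numbering used throughout: seven-membered ring C1(Me)=C2–C3–C4(Me)–C8(H)–C9(OAr)–C10, five-membered ring C4–C5(=O)–C6–C7(OH)(i-Pr)–C8; β is the face of the C4 methyl group.
2. The retrosynthesis cuts, in order: C9–O (ester), the C5 oxygen (back to a C5=C6 alkene), C7–i-Pr, C4–C5 (4π electrocyclisation), C7–C8 (vinyllithium plus enal), and C8 itself (one carbon inserted between C9 and C4).
3. Forward: Birch diene from 2,5-dimethylanisole, dibromocarbene ring expansion to the seven-membered bromodienone, side chain attached at C8, five-membered ring closed by a silicon-directed Nazarov cyclisation, then C5 oxygenation, isopropyl addition and esterification.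
4. Enabling feature: the carbinol carbon C7 and the quaternary C4 sit 1,3 across the five-membered ring, so C5=C6–C7(=O)–C8=C4 is a divinyl ketone (pentadienyl cation) whose C8=C4 alkene already lies in the seven-membered ring and whose C5 can carry silicon.
5. Stereochemistry: C9 comes from a CBS reduction; it steers the conrotation (C4) and the enolate protonation (C8); C7 follows by α-face addition; C9 is inverted in the Mitsunobu esterification.

Key step: step 10

Assumption: the conrotation is taken to form C4–C5 on the face away from the pseudoaxial C9 silyloxy group and the enolate to be protonated anti to the angular methyl; the (R) configuration chosen at C9 and its late inversion rest on this model, which is a prediction.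

**Route**

Step 1
Reactants: 1 3-(trimethylsilyl)prop-2-yn-1-ol
Product: 2 (E)-3-(trimethylsilyl)prop-2-en-1-ol
Conditions: Red-Al, Et2O, 0 °C to rt; aqueous work-up
Reagents that add atoms: none
Why: Alkoxide-directed trans-hydroalumination of a propargylic alcohol followed by protonolysis should give the E-vinylsilane only.

Step 2
Reactants: 2 (E)-3-(trimethylsilyl)prop-2-en-1-ol
Product: 3 (E)-3-(trimethylsilyl)prop-2-enal
Conditions: activated MnO2, CH2Cl2, rt
Reagents that add atoms: none
Why: Manganese dioxide oxidation of an allylic alcohol stops at the enal and should leave the alkene geometry intact.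

Step 3
Reactants: 4 2,5-dimethylanisole
Product: 5 1-methoxy-2,5-dimethylcyclohexa-1,4-diene
Conditions: Li, liquid NH3, THF, t-BuOH, −78 to −33 °C
Reagents that add atoms: none
Why: Birch reduction leaves the methoxy and both methyl groups on sp2 carbons, which should give the unconjugated 1,4-diene with a tetrasubstituted enol ether.

Step 4
Reactants: 5 1-methoxy-2,5-dimethylcyclohexa-1,4-diene
Product: 6 7,7-dibromo-1-methoxy-3,6-dimethylbicyclo[4.1.0]hept-3-ene (racemic)
Conditions: CHBr3, KOt-Bu, pentane, −20 to 0 °C; used crude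
Reagents that add atoms: bromoform, BrC(Br)Br
Why: Dibromocarbene cyclopropanation is electrophilic and should take the electron-rich enol ether alkene in preference to the trisubstituted alkene.

Step 5
Reactants: 6 7,7-dibromo-1-methoxy-3,6-dimethylbicyclo[4.1.0]hept-3-ene
Product: 7 2-bromo-3,6-dimethylcyclohepta-2,5-dien-1-one
Conditions: AgNO3, CaCO3, acetone–H2O, 0 °C to rt; used without chromatography
Reagents that add atoms: water, O
Why: Silver-assisted loss of bromide with disrotatory cyclopropyl-to-allyl opening (ring expansion of alkoxy-gem-dihalocyclopropanes to 2-halocycloalk-2-enones) gives a methoxy-stabilised cation that water captures at C9 with loss of methanol, so the carbene carbon becomes C8 bearing bromine; buffering, low temperature and prompt use guard against loss of HBr to the tropone.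

Step 6
Reactants: 7 2-bromo-3,6-dimethylcyclohepta-2,5-dien-1-one
Product: 8 (1R)-2-bromo-3,6-dimethylcyclohepta-2,5-dien-1-ol
Conditions: (S)-Me-CBS (20 mol%), catecholborane, toluene, −78 °C
Reagents that add atoms: none
Why: Corey–Bakshi–Shibata reduction of an α-bromo enone, in which the bromoalkenyl arm is the large group and the C10 methylene the small one, should give the (R) carbinol at C9; catecholborane at −78 °C does not hydroborate the ring alkene.

Step 7
Reactants: 8 (1R)-2-bromo-3,6-dimethylcyclohepta-2,5-dien-1-ol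
Product: 9 tert-butyl{[(1R)-2-bromo-3,6-dimethylcyclohepta-2,5-dien-1-yl]oxy}dimethylsilane
Conditions: TBSCl, imidazole, DMF, rt
Reagents that add atoms: tert-butyldimethylsilyl chloride, CC(C)(C)[Si](C)(C)Cl
Why: Standard silylation of a secondary allylic alcohol; the bulky ether later serves as the stereocontrol element.

Step 8
Reactants: 9 tert-butyl{[(1R)-2-bromo-3,6-dimethylcyclohepta-2,5-dien-1-yl]oxy}dimethylsilane; 3 (E)-3-(trimethylsilyl)prop-2-enal
Product: 11 (E)-1-[(7R)-7-(tert-butyldimethylsilyloxy)-2,5-dimethylcyclohepta-1,4-dien-1-yl]-3-(trimethylsilyl)prop-2-en-1-ol (both carbinol epimers), via vinyllithium 10 (not isolated)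
Conditions: t-BuLi (2.1 equiv), Et2O, −78 °C; then 3, −78 °C; H2O
Reagents that add atoms: none
Why: Lithium–bromine exchange at −78 °C is faster than deprotonation of the doubly allylic C3 methylene, and the vinyllithium adds 1,2 to the enal; the new carbinol centre is removed in step 9.

Step 9
Reactants: 11 (E)-1-[(7R)-7-(tert-butyldimethylsilyloxy)-2,5-dimethylcyclohepta-1,4-dien-1-yl]-3-(trimethylsilyl)prop-2-en-1-ol
Product: 12 (E)-1-[(7R)-7-(tert-butyldimethylsilyloxy)-2,5-dimethylcyclohepta-1,4-dien-1-yl]-3-(trimethylsilyl)prop-2-en-1-one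
Conditions: Dess–Martin periodinane, NaHCO3, CH2Cl2, 0 °C
Reagents that add atoms: none
Why: Buffered Dess–Martin oxidation of a bis-allylic alcohol gives the cross-conjugated divinyl ketone from both epimers without touching the vinylsilane or the silyl ether.

Step 10
Reactants: 12 (E)-1-[(7R)-7-(tert-butyldimethylsilyloxy)-2,5-dimethylcyclohepta-1,4-dien-1-yl]-3-(trimethylsilyl)prop-2-en-1-one
Product: 14 (4S,8S,9R)-9β-(tert-butyldimethylsilyloxy)-1,4β-dimethyl-8αH-bicyclo[5.3.0]deca-1,5-dien-7-one (plan numbering; trans-fused), via iron dienolate 13 (not isolated)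
Conditions: FeCl3 (1.1 equiv), CH2Cl2, −50 to −10 °C; pH 7 buffer at −30 °C
Reagents that add atoms: none
Why: FeCl3 binds the carbonyl to give the pentadienyl cation C5=C6–C7(OFe)–C8=C4, which closes by conrotatory 4π electrocyclisation (Nazarov cyclisation in its silicon-directed form, known for cycloalkenyl β-silylvinyl ketones) to form C4–C5 and the quaternary C4. The five-membered ring C4–C5–C6–C7–C8 closes in this one electrocyclic event across the termini of the cation, onto the seven-membered ring already in place. The resulting oxyallyl cation over C6–C7–C8 is β to silicon, so chloride-assisted loss of the silyl group gives the C5=C6 alkene (C4 has no hydrogen to lose) and iron dienolate 13, which is protonated at C8 on the cold quench. C4 is controlled by the C9 silyloxy group, which lies pseudoaxial to avoid A(1,2) strain with the complexed acyl group, so that C5 should bond to the face of C4 away from it and the methyl group ends cis to the silyl ether. C8 is controlled by the angular methyl and the silyloxy group, both on the β face, so that the proton should enter from the α face and give the trans ring fusion. The step needs ring closure to outrun protodesilylation and migration of the C3 hydrogen, which the fully substituted C8, the E-vinylsilane (silicon outside) and the low temperature favour.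

Step 11
Reactants: 14 (4S,8S,9R)-9β-(tert-butyldimethylsilyloxy)-1,4β-dimethyl-8αH-bicyclo[5.3.0]deca-1,5-dien-7-one
Product: 16 (4R,5S,8S,9R)-9β-(tert-butyldimethylsilyloxy)-5α-hydroxy-1,4β-dimethyl-8αH-bicyclo[5.3.0]dec-1-en-7-one, via β-boryl ketone 15 (not isolated)
Conditions: B2pin2, CuCl (5 mol%), DPEphos (5 mol%), NaOt-Bu (10 mol%), MeOH (2 equiv), THF, rt; then NaBO3·4H2O, THF–H2O, rt
Reagents that add atoms: sodium perborate, [Na+].[O-]OB=O
Why: Copper-catalysed conjugate borylation of an enone puts boron on the β-carbon C5, expected anti to the angular methyl, and perborate oxidation proceeds with retention; the C5 configuration is erased in step 13, so either epimer serves.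

Step 12
Reactants: 16 (4R,5S,8S,9R)-9β-(tert-butyldimethylsilyloxy)-5α-hydroxy-1,4β-dimethyl-8αH-bicyclo[5.3.0]dec-1-en-7-one
Product: 17 (4R,5S,7R,8S,9R)-9β-(tert-butyldimethylsilyloxy)-7α-isopropyl-1,4β-dimethyl-8αH-bicyclo[5.3.0]dec-1-ene-5α,7β-diol
Conditions: i-PrMgCl (4 equiv), anhydrous CeCl3 (4 equiv), THF, −78 °C, 1 h; then 16, −78 to −40 °C; aq. NH4Cl
Reagents that add atoms: isopropylmagnesium chloride, CC(C)[Mg]Cl
Why: Organocerium 1,2-addition (weakly basic, so enolisation at C8, reduction and retro-aldol are suppressed): the first equivalent forms the C5 alkoxide and the isopropyl group should then enter C7 from the α face, anti to the C8–C9 bond, the silyloxy group and the angular methyl, which sets the β-hydroxyl at C7.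

Step 13
Reactants: 17 (4R,5S,7R,8S,9R)-9β-(tert-butyldimethylsilyloxy)-7α-isopropyl-1,4β-dimethyl-8αH-bicyclo[5.3.0]dec-1-ene-5α,7β-diol
Product: 18 (4R,7R,8S,9R)-9β-(tert-butyldimethylsilyloxy)-7β-hydroxy-7α-isopropyl-1,4β-dimethyl-8αH-bicyclo[5.3.0]dec-1-en-5-one
Conditions: TPAP (5 mol%), NMO, 4 Å MS, CH2Cl2, rt
Reagents that add atoms: none
Why: Ley–Griffith oxidation converts the secondary C5 alcohol to the ketone under neutral conditions, while the tertiary C7 alcohol cannot be oxidised.

Step 14
Reactants: 18 (4R,7R,8S,9R)-9β-(tert-butyldimethylsilyloxy)-7β-hydroxy-7α-isopropyl-1,4β-dimethyl-8αH-bicyclo[5.3.0]dec-1-en-5-one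
Product: 19 (4R,7R,8S,9R)-7β,9β-dihydroxy-7α-isopropyl-1,4β-dimethyl-8αH-bicyclo[5.3.0]dec-1-en-5-one
Conditions: HF·pyridine, pyridine, THF, 0 °C to rt
Reagents that add atoms: none
Why: Buffered fluoride desilylation frees the C9 alcohol without the basic conditions that could open or dehydrate the β-hydroxy ketone.

Step 15
Reactants: 19 (4R,7R,8S,9R)-7β,9β-dihydroxy-7α-isopropyl-1,4β-dimethyl-8αH-bicyclo[5.3.0]dec-1-en-5-one; 20 4-acetoxybenzoic acid
Product: 21 (4R,7R,8S,9S)-7β-hydroxy-7α-isopropyl-1,4β-dimethyl-5-oxo-8αH-bicyclo[5.3.0]dec-1-en-9α-yl 4-acetoxybenzoate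
Conditions: PPh3, DIAD, toluene, 0 °C to rt (acid present before DIAD is added)
Reagents that add atoms: none
Why: Mitsunobu esterification displaces the activated C9 oxygen with the carboxylate under inversion, which turns the β-carbinol into the α-ester; the tertiary C7 alcohol is not activated.

Step 16
Reactants: 21 (4R,7R,8S,9S)-7β-hydroxy-7α-isopropyl-1,4β-dimethyl-5-oxo-8αH-bicyclo[5.3.0]dec-1-en-9α-yl 4-acetoxybenzoate
Product: 22 (4R,7R,8S,9S)-7β-hydroxy-7α-isopropyl-1,4β-dimethyl-5-oxo-8αH-bicyclo[5.3.0]dec-1-en-9α-yl 4-hydroxybenzoate (CNP0238517.1)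
Conditions: K2CO3 (0.2 equiv), MeOH, 0 °C; aq. NH4Cl
Reagents that add atoms: none
Why: Transesterification of the aryl acetate is far faster than attack on the hindered secondary benzoate, and the cold, brief, weakly basic conditions should spare the β-hydroxy ketone.

**Compound list**

1 | 3-(trimethylsilyl)prop-2-yn-1-ol | C[Si](C)(C)C#CCO | starting material
2 | (E)-3-(trimethylsilyl)prop-2-en-1-ol | C[Si](C)(C)/C=C/CO | intermediate
3 | (E)-3-(trimethylsilyl)prop-2-enal | C[Si](C)(C)/C=C/C=O | intermediate
4 | 2,5-dimethylanisole | COc1cc(C)ccc1C | starting material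
5 | 1-methoxy-2,5-dimethylcyclohexa-1,4-diene | COC1=C(C)CC=C(C)C1 | intermediate
6 | 7,7-dibromo-1-methoxy-3,6-dimethylbicyclo[4.1.0]hept-3-ene (racemic) | COC12CC(C)=CCC1(C)C2(Br)Br | intermediate
7 | 2-bromo-3,6-dimethylcyclohepta-2,5-dien-1-one | CC1=CCC(C)=C(Br)C(=O)C1 | intermediate
8 | (1R)-2-bromo-3,6-dimethylcyclohepta-2,5-dien-1-ol | CC1=CCC(C)=C(Br)[C@H](O)C1 | intermediate
9 | tert-butyl{[(1R)-2-bromo-3,6-dimethylcyclohepta-2,5-dien-1-yl]oxy}dimethylsilane | CC1=CCC(C)=C(Br)[C@H](O[Si](C)(C)C(C)(C)C)C1 | intermediate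
10 | vinyllithium from 9, lithium in place of bromine (not isolated) | CC1=CCC(C)=C([Li])[C@H](O[Si](C)(C)C(C)(C)C)C1 | intermediate
11 | (E)-1-[(7R)-7-(tert-butyldimethylsilyloxy)-2,5-dimethylcyclohepta-1,4-dien-1-yl]-3-(trimethylsilyl)prop-2-en-1-ol, both carbinol epimers | CC1=CCC(C)=C(C(O)/C=C/[Si](C)(C)C)[C@H](O[Si](C)(C)C(C)(C)C)C1 | intermediate
12 | (E)-1-[(7R)-7-(tert-butyldimethylsilyloxy)-2,5-dimethylcyclohepta-1,4-dien-1-yl]-3-(trimethylsilyl)prop-2-en-1-one | CC1=CCC(C)=C(C(=O)/C=C/[Si](C)(C)C)[C@H](O[Si](C)(C)C(C)(C)C)C1 | intermediate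
13 | dichloroiron(III) dienolate C5=C6–C7(OFeCl2)=C8 of 14 (not isolated) | CC1=CC[C@@]2(C)C=CC(O[Fe](Cl)Cl)=C2[C@H](O[Si](C)(C)C(C)(C)C)C1 | intermediate
14 | (4S,8S,9R)-9β-(tert-butyldimethylsilyloxy)-1,4β-dimethyl-8αH-bicyclo[5.3.0]deca-1,5-dien-7-one, trans-fused | CC1=CC[C@@]2(C)C=CC(=O)[C@@H]2[C@H](O[Si](C)(C)C(C)(C)C)C1 | intermediate
15 | 5α-(pinacolatoboryl) ketone from 14 (not isolated) | CC1=CC[C@@]2(C)[C@@H](B3OC(C)(C)C(C)(C)O3)CC(=O)[C@@H]2[C@H](O[Si](C)(C)C(C)(C)C)C1 | intermediate
16 | (4R,5S,8S,9R)-9β-(tert-butyldimethylsilyloxy)-5α-hydroxy-1,4β-dimethyl-8αH-bicyclo[5.3.0]dec-1-en-7-one | CC1=CC[C@@]2(C)[C@@H](O)CC(=O)[C@@H]2[C@H](O[Si](C)(C)C(C)(C)C)C1 | intermediate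
17 | (4R,5S,7R,8S,9R)-9β-(tert-butyldimethylsilyloxy)-7α-isopropyl-1,4β-dimethyl-8αH-bicyclo[5.3.0]dec-1-ene-5α,7β-diol | CC1=CC[C@@]2(C)[C@@H](O)C[C@@](O)(C(C)C)[C@@H]2[C@H](O[Si](C)(C)C(C)(C)C)C1 | intermediate
18 | (4R,7R,8S,9R)-9β-(tert-butyldimethylsilyloxy)-7β-hydroxy-7α-isopropyl-1,4β-dimethyl-8αH-bicyclo[5.3.0]dec-1-en-5-one | CC1=CC[C@@]2(C)C(=O)C[C@@](O)(C(C)C)[C@@H]2[C@H](O[Si](C)(C)C(C)(C)C)C1 | intermediate
19 | (4R,7R,8S,9R)-7β,9β-dihydroxy-7α-isopropyl-1,4β-dimethyl-8αH-bicyclo[5.3.0]dec-1-en-5-one | CC1=CC[C@@]2(C)C(=O)C[C@@](O)(C(C)C)[C@@H]2[C@H](O)C1 | intermediate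
20 | 4-acetoxybenzoic acid | CC(=O)Oc1ccc(cc1)C(=O)O | starting material
21 | (4R,7R,8S,9S)-7β-hydroxy-7α-isopropyl-1,4β-dimethyl-5-oxo-8αH-bicyclo[5.3.0]dec-1-en-9α-yl 4-acetoxybenzoate | CC1=CC[C@@]2(C)C(=O)C[C@@](O)(C(C)C)[C@@H]2[C@@H](OC(=O)c2ccc(OC(C)=O)cc2)C1 | intermediate
22 | (4R,7R,8S,9S)-7β-hydroxy-7α-isopropyl-1,4β-dimethyl-5-oxo-8αH-bicyclo[5.3.0]dec-1-en-9α-yl 4-hydroxybenzoate (CNP0238517.1) | CC1=CC[C@@]2(C)C(=O)C[C@@](O)(C(C)C)[C@@H]2[C@@H](OC(=O)c2ccc(O)cc2)C1 | target

**Step count**

Total: 16 steps. Longest linear sequence: 14 steps (steps 3 to 16, from 2,5-dimethylanisole); steps 1 and 2 make the enal that joins in step 8.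

**Steps most likely to fail**

Step 10. Closure at the fully substituted C4 terminus, which carries an inside methyl group, may be slower than protodesilylation of the vinylsilane, acid-promoted migration of the doubly allylic C3 hydrogen, or loss of the silyloxy group from the iron enolate. The sense of conrotation or of the C8 protonation may also depart from the model. The fallback reaches the same C4–C5 bond by a gold-catalysed acyloxy-shift/electrocyclisation sequence in place of the Lewis-acid route. It sets out from bromide 9: Sonogashira coupling with prop-2-yn-1-yl acetate (Pd(PPh3)2Cl2, CuI, i-Pr2NH) would give enynyl acetate F1. A cationic gold(I) catalyst (Ph3PAuNTf2, wet CH2Cl2, rt) would then effect the 3,3-acetoxy shift to the acetoxyallene, 4π closure of the gold-bound pentadienyl cation onto C4 and a 1,2-hydride shift to dienyl acetate F2. Hydrolysis of F2 in the wet medium returns to the route at enone 14. The C5 terminus is an unsubstituted methylene in this variant and no strong Lewis acid meets the silyl ether.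

Step 15. The hindered C9 oxyphosphonium ion may eliminate towards C8 or C10, or may not form at all, instead of being displaced. The fallback replaces redox activation by sulfonate displacement. It sets out from diol 19: chloromethanesulfonyl chloride and pyridine at 0 °C would sulfonylate only the secondary alcohol to give chloromethanesulfonate F3. Caesium 4-acetoxybenzoate (from 20 and Cs2CO3) with 18-crown-6 in toluene at 80 °C would displace it with inversion and return to the route at ester 21.

Step 12. Transfer of the branched isopropyl group to the congested C7 ketone may lose to β-hydride reduction, to enolisation towards C8 (which would also scramble the ring fusion) or to retro-aldol opening of the C5 alkoxide, and the facial selectivity may be incomplete. The fallback uses a smaller sp2 nucleophile that has no transferable β-hydride and reduces the side chain afterwards. It sets out from hydroxy ketone 16: isopropenylmagnesium bromide with CeCl3 (THF, −78 °C) would give isopropenyl carbinol F4. Hydrogenation over Wilkinson's catalyst (H2, RhCl(PPh3)3, benzene) should saturate the 1,1-disubstituted alkene and leave the trisubstituted C1=C2 alkene, returning to the route at diol 17.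

**Further compounds**

F1 | step 10 | 3-[(7R)-7-(tert-butyldimethylsilyloxy)-2,5-dimethylcyclohepta-1,4-dien-1-yl]prop-2-yn-1-yl acetate | CC1=CCC(C)=C(C#CCOC(C)=O)[C@H](O[Si](C)(C)C(C)(C)C)C1
F2 | step 10 | 9β-(tert-butyldimethylsilyloxy)-1,4β-dimethylbicyclo[5.3.0]deca-1,5,7-trien-7-yl acetate (C7=C8 dienyl acetate) | CC1=CC[C@@]2(C)C=CC(OC(C)=O)=C2[C@H](O[Si](C)(C)C(C)(C)C)C1
F3 | step 15 | 7β-hydroxy-7α-isopropyl-1,4β-dimethyl-5-oxo-8αH-bicyclo[5.3.0]dec-1-en-9β-yl chloromethanesulfonate | CC1=CC[C@@]2(C)C(=O)C[C@@](O)(C(C)C)[C@@H]2[C@H](OS(=O)(=O)CCl)C1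
F4 | step 12 | 9β-(tert-butyldimethylsilyloxy)-1,4β-dimethyl-7α-(prop-1-en-2-yl)-8αH-bicyclo[5.3.0]dec-1-ene-5α,7β-diol | CC1=CC[C@@]2(C)[C@@H](O)C[C@@](O)(C(C)=C)[C@@H]2[C@H](O[Si](C)(C)C(C)(C)C)C1
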